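**Assumption:** Angustone B (C25H24O6) has no stereocenters and no stereogenic alkene. The prenyl terminus carries two methyls, and the chromene C=C sits in a ring. "Single enantiomer" therefore only means the achiral target, and no step sets stereochemistry.

## Retrosynthetic overview
1. Disconnect the isoflavone C3–C1' bond by Suzuki coupling of a 3-iodochromone (A-ring) with an aryl-Bpin (B-ring).
2. A-ring: the γ-pyrone is closed by enaminone/I2 cyclisation through the only free ortho-OH of a mono-protected, symmetrical 2',6'-dihydroxyacetophenone. The 6-prenyl group is then installed by a peri-carbonyl-controlled aromatic Claisen of a 5-O-(1,1-dimethylallyl) ether (proposed new step).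
3. B-ring: the 2,2-dimethylchromene pyran ring is formed first, from resorcinol bis-MOM by directed ortho-metalation, prenal addition and o-quinone-methide 6π-oxa-electrocyclisation. Ortho-metalation/borylation then places Bpin at C6.
4. Ring order: B-ring pyran, then A-ring pyranone, then the prenyl group, then the biaryl bond, then global deprotection.

## Route

**Step 1**
Reactants: 1 (2',4',6'-trihydroxyacetophenone)
Product: 2 (1-[2,6-dihydroxy-4-(methoxymethoxy)phenyl]ethanone)
Conditions: MOMCl (1.0 equiv), K2CO3 (1.1 equiv), acetone, 0 °C → rt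
Reagents that add atoms: MOMCl, COCCl
Why: The 4-OH is the most acidic and is not H-bonded to the carbonyl, so mono-alkylation is selective (Williamson-type MOM protection). The remaining 2,6-diOH pair is symmetry-equivalent, so all later regiochemistry is fixed.

**Step 2**
Reactants: 2; 3 (3-chloro-3-methylbut-1-yne)
Product: 4 (1-[2-hydroxy-4-(methoxymethoxy)-6-((2-methylbut-3-yn-2-yl)oxy)phenyl]ethanone)
Conditions: 3 (1.3 equiv), K2CO3, KI, CuI (10 mol %), DMF, 60 °C
Reagents that add atoms: none beyond numbered reactant 3
Why: Cu-assisted O-alkylation with a tertiary propargyl chloride (Godfrey-type). Because of the symmetry of 2, mono-alkylation gives a single constitutional isomer. The second OH is chelated and hindered, which limits dialkylation.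

**Step 3**
Reactants: 4
Product: 5 (1-[2-hydroxy-4-(methoxymethoxy)-6-((2-methylbut-3-en-2-yl)oxy)phenyl]ethanone)
Conditions: H2 (1 atm), Lindlar catalyst, quinoline, EtOAc, rt
Reagents that add atoms: none (H2 adds only hydrogen)
Why: Lindlar semihydrogenation takes the terminal alkyne to the 1,1-dimethylallyl (reverse-prenyl) ether. No halide or other reducible group is present at this stage, and MOM and the ketone are untouched.

**Step 4**
Reactants: 5
Product: 6 ((E)-3-(dimethylamino)-1-[2-hydroxy-4-(MOMO)-6-((2-methylbut-3-en-2-yl)oxy)phenyl]prop-2-en-1-one)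
Conditions: DMF-DMA (3 equiv), toluene, 80 °C, 12 h
Reagents that add atoms: DMF-DMA, CN(C)C(OC)OC
Why: Bredereck-type enaminone formation at the acetyl CH3. The temperature is kept at 80 °C to avoid premature Claisen of the tertiary allyl ether.

**Step 5**
Reactants: 6
Product: 7 (3-iodo-7-(MOMO)-5-((2-methylbut-3-en-2-yl)oxy)-4H-chromen-4-one)
Conditions: I2 (1.3 equiv), CH2Cl2, rt, 2 h; aq Na2S2O3 work-up
Reagents that add atoms: I2, II
Why: Iodination of the enaminone followed by attack of the free 2'-OH and loss of HNMe2 gives the 3-iodochromone (standard enaminone/I2 chromone synthesis). The only free ortho-OH closes the ring, so the tertiary allyloxy group necessarily ends up at C5.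

**Step 6**
Reactants: 7
Product: 8 (5-hydroxy-3-iodo-7-(MOMO)-6-(3-methylbut-2-en-1-yl)-4H-chromen-4-one)
Conditions: PhNEt2 (0.05 M), BHT (10 mol %), sealed tube, 140 °C, 3 h
Reagents that add atoms: none
Why: Proposed new method: this is a chelation-assisted aromatic Claisen [3,3] of a 5-O-(1,1-dimethylallyl) chromone, a substrate class not reported to my knowledge. C4a is a ring-fusion carbon, so C6 is the only possible ortho terminus and no C8 isomer can form. The peri C4=O forces the O-allyl group onto the C6 side, which pre-organises the chair transition state. The product is stabilised by the 5-OH···O=C4 chelate. The α,α-dimethylallyl ether delivers the linear prenyl group (O–CMe2–CH=CH2 → Ar–CH2–CH=CMe2). The closest known reaction is reverse-prenyl aryl ether → ortho-prenylphenol Claisen rearrangement. The 3-iodide, MOM and the prenyl group should survive.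

**Step 7**
Reactants: 9 (resorcinol)
Product: 10 (1,3-bis(methoxymethoxy)benzene)
Conditions: NaH (2.4 equiv), MOMCl (2.4 equiv), THF/DMF, 0 °C → rt
Reagents that add atoms: MOMCl, COCCl
Why: Standard double Williamson MOM protection. The symmetric product sets up directed metalation at C2.

**Step 8**
Reactants: 10; 11 (3-methylbut-2-enal, prenal)
Product: 12 (3-methyl-1-[2,6-bis(MOMO)phenyl]but-2-en-1-ol)
Conditions: n-BuLi (1.1 equiv), THF, 0 °C, 1 h; then 11 (1.2 equiv), −78 °C → rt; aq NH4Cl
Reagents that add atoms: none beyond numbered reactant 11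
Why: Directed ortho-metalation between the two OMOM groups followed by 1,2-addition of the aryllithium to the enal. The product is a secondary alcohol and an achiral racemate, so no stereochemistry matters here.

**Step 9**
Reactants: 12
Product: 13 (2,2-dimethyl-2H-chromen-5-ol)
Conditions: TsOH·H2O (1.0 equiv), MeOH, 45 °C, 4 h
Reagents that add atoms: none (MOM groups and H2O are lost)
Why: Acid removes the MOM groups and ionises the electron-rich benzylic/allylic alcohol. This gives a vinyl-o-quinone methide, which undergoes 6π-oxa-electrocyclisation to the 2,2-dimethyl-2H-chromene, as in salicylaldehyde plus alkenyl Grignard routes. Both oxygens of the symmetric precursor are equivalent, so there is a single regioisomer, with OH at C5 next to the vinyl carbon as required.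

**Step 10**
Reactants: 13
Product: 14 (5-(methoxymethoxy)-2,2-dimethyl-2H-chromene)
Conditions: MOMCl (1.5 equiv), i-Pr2NEt (2 equiv), CH2Cl2, 0 °C → rt
Reagents that add atoms: MOMCl, COCCl
Why: Plain phenol MOM protection to install a strong ortho-directing group. The chromene C=C is untouched.

**Step 11**
Reactants: 14
Product: 15 (2-[5-(MOMO)-2,2-dimethyl-2H-chromen-6-yl]-4,4,5,5-tetramethyl-1,3,2-dioxaborolane)
Conditions: n-BuLi (1.3 equiv), THF, 0 °C, 1.5 h; then i-PrO-Bpin (1.5 equiv), −78 °C → rt
Reagents that add atoms: 2-isopropoxy-4,4,5,5-tetramethyl-1,3,2-dioxaborolane, CC(C)OB1OC(C)(C)C(C)(C)O1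
Why: Directed ortho-lithiation by OMOM. C6 is the only position ortho to OMOM, because C4a is substituted, and the lithium is trapped as the pinacol boronate.

**Step 12**
Reactants: 8; 15
Product: 16 (5-hydroxy-7-(MOMO)-3-[5-(MOMO)-2,2-dimethyl-2H-chromen-6-yl]-6-prenyl-4H-chromen-4-one)
Conditions: Pd(PPh3)4 (5 mol %), 2 M aq Na2CO3, DME, 80 °C, 6 h
Reagents that add atoms: none beyond numbered reactants
Why: Suzuki–Miyaura coupling of a 3-iodochromone with an ortho-alkoxyaryl-Bpin is the standard isoflavone synthesis. The prenyl alkene, chromene, MOM groups and chelated 5-OH are compatible.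

**Step 13**
Reactants: 16
Product: 17 (Angustone B)
Conditions: TMSOTf (4 equiv), 2,2'-bipyridyl (6 equiv), MeCN, 0 °C → rt; then H2O, rt
Reagents that add atoms: none (water only hydrolyses the pyridinium acetal intermediates; the phenol oxygens come from the substrate)
Why: Mild, essentially non-acidic removal of both aryl MOM ethers (TMSOTf/bipyridyl method). This avoids acid-induced chromane formation from the prenyl group and avoids chromene solvolysis.

## Compound list
1 | 2',4',6'-trihydroxyacetophenone | CC(=O)c1c(O)cc(O)cc1O | starting material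
2 | 1-[2,6-dihydroxy-4-(methoxymethoxy)phenyl]ethanone | CC(=O)c1c(O)cc(OCOC)cc1O | intermediate
3 | 3-chloro-3-methylbut-1-yne | CC(C)(Cl)C#C | starting material
4 | 2-hydroxy-4-MOMO-6-(2-methylbut-3-yn-2-yloxy)acetophenone | CC(=O)c1c(O)cc(OCOC)cc1OC(C)(C)C#C | intermediate
5 | 2-hydroxy-4-MOMO-6-(2-methylbut-3-en-2-yloxy)acetophenone | CC(=O)c1c(O)cc(OCOC)cc1OC(C)(C)C=C | intermediate
6 | (E)-enaminone of 5 | CN(C)/C=C/C(=O)c1c(O)cc(OCOC)cc1OC(C)(C)C=C | intermediate
7 | 3-iodo-7-MOMO-5-(2-methylbut-3-en-2-yloxy)chromone | C=CC(C)(C)Oc1cc(OCOC)cc2occ(I)c(=O)c12 | intermediate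
8 | 5-hydroxy-3-iodo-7-MOMO-6-prenylchromone | CC(C)=CCc1c(OCOC)cc2occ(I)c(=O)c2c1O | intermediate
9 | resorcinol | Oc1cccc(O)c1 | starting material
10 | 1,3-bis(methoxymethoxy)benzene | COCOc1cccc(OCOC)c1 | intermediate
11 | 3-methylbut-2-enal (prenal) | CC(C)=CC=O | starting material
12 | 1-[2,6-bis(MOMO)phenyl]-3-methylbut-2-en-1-ol | CC(C)=CC(O)c1c(OCOC)cccc1OCOC | intermediate
13 | 2,2-dimethyl-2H-chromen-5-ol | CC1(C)C=Cc2c(O)cccc2O1 | intermediate
14 | 5-MOMO-2,2-dimethyl-2H-chromene | CC1(C)C=Cc2c(OCOC)cccc2O1 | intermediate
15 | 5-MOMO-2,2-dimethylchromen-6-yl-Bpin | CC1(C)C=Cc2c(OCOC)c(B3OC(C)(C)C(C)(C)O3)ccc2O1 | intermediate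
16 | bis-MOM isoflavone | CC(C)=CCc1c(OCOC)cc2occ(-c3ccc4c(c3OCOC)C=CC(C)(C)O4)c(=O)c2c1O | intermediate
17 | Angustone B | CC(C)=CCc1c(O)cc2occ(-c3ccc4c(c3O)C=CC(C)(C)O4)c(=O)c2c1O | target

## Totals
Total steps: 13. Longest linear sequence: 8 (1 → 2 → 4 → 5 → 6 → 7 → 8 → 16 → 17; the B-ring branch is 5 steps).

## Three steps most likely to fail
1. **Step 6 (proposed new Claisen).** The tertiary aryl allyl ether may ionise and lose isoprene, or decompose before it rearranges.
   - Fallback (known chemistry): abandon the Claisen and use the symmetric-arene route. Tris-MOM phloroglucinol is lithiated (n-BuLi) and C-prenylated with prenyl bromide/CuI. A second directed metalation with N-methoxy-N-methylacetamide gives the tris-MOM prenyl acetophenone. Chelation-assisted removal of the less hindered ortho-MOM (MgBr2 or TMSBr) then gives the 2'-OH ketone. Enaminone/I2 closure gives 8, with C6/C8 isomers separated by chromatography.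
2. **Step 11 (C6 ortho-lithiation and borylation of the chromene).** BuLi could add to the chromene C=C or lithiate at C8.
   - Fallback (known chemistry): build the B-ring from 4-bromoresorcinol bis-MOM. Lithiate C2 with LDA, add prenal, and cyclise with TsOH/MeOH to give 6-bromo-2,2-dimethylchromen-5-ol. Re-protect as MOM and apply Miyaura borylation (B2pin2, Pd(dppf)Cl2, KOAc) to reach 15.
3. **Step 2 (mono tertiary-propargylation of a chelated, hindered phenol).** It may give low conversion, bis-alkylation, or Cu-acetylide side products.
   - Fallback (known chemistry): alkylate diol 2 directly with 2-methylbut-3-en-2-yl trichloroacetimidate and catalytic BF3·OEt2 or TMSOTf in CH2Cl2 at 0 °C. This gives 5 in one step and removes both the propargylation and the Lindlar reduction.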